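**Plan**
- Retrosynthetic cuts, in order: the 7-O–CH3 bond; C4a–C5 of ring A; C8–C8a (keto ester onto ring C); C2–C3 and O1–C8a of ring C (aldehyde plus four-carbon diene); the aryl C2'–geranyl bond.
- Forward order: geranylated ring B aldehyde, then ring C as a δ-lactone by hetero-Diels–Alder reaction, recast as a dihydropyranone when the prenylated acetoacetate is added, then ring A, then the 7-O-methyl group.
- Enabling feature: ring A is an acylphloroglucinol (oxygen on C5, C7 and C8a, acyl carbon C4 on C4a), the pattern of a Claisen-folded tetraketide. Its C8a oxygen is O1 of ring C, so a dihydropyranone that carries the C5–C8 keto ester chain can only close C4a–C5.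
- The ester is tert-butyl so that heat alone converts it into an acylketene; no base meets the pyranone, whose ring could otherwise open by retro-oxa-Michael reaction and racemise C2.
- Stereochemistry: C2 is the only stereocentre; it is set S in the Ti(OiPr)4/(S)-BINOL hetero-Diels–Alder step and carried through unchanged. The E alkene comes from geranyl bromide.

Key step: step 6

Assumption: the Ti(OiPr)4/(S)-BINOL complex is taken to direct the silyl dienolate to the Si face of the aryl aldehyde; should lactone 11 form with the R configuration, (R)-BINOL is used in step 3.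

Remark: prenyl = 3-methylbut-2-enyl; geranyl = (2E)-3,7-dimethylocta-2,6-dienyl. Compounds 14, 17 and 18 are mixtures at the enolisable carbon that bears the prenyl group (it becomes sp2 in ring A), 17 also at its lactol carbon and 20 at C4a.

Step 1
Reactants: 1 veratraldehyde; 2 geranyl bromide
Product: 6 2-geranyl-3,4-dimethoxybenzaldehyde, via lithium amino alkoxide 3 (not isolated), via C2-aryllithium 4 (not isolated), via geranylated amino alkoxide 5 (not isolated)
Conditions: Me2NCH2CH2NHMe, n-BuLi, THF, −20 °C; n-BuLi (1.5 equiv), −20 °C; CuBr·SMe2 (10 mol %), 2 (2 equiv), −78 → 0 °C; 1 M HCl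
Reagents that add atoms: none
Why: Directed ortho-metalation of the in situ protected aldehyde, in which the lithium α-amino alkoxide and the 3-methoxy group together direct lithiation to C2, followed by copper-catalysed SN2 allylation at the primary carbon of the allylic bromide, which should keep the E alkene.

Step 2
Reactants: 7 methyl (2E)-3-methoxybut-2-enoate
Product: 9 1,3-dimethoxy-1-(trimethylsilyloxy)buta-1,3-diene, via lithium dienolate 8 (not isolated)
Conditions: LiN(iPr)2, THF, −78 °C; Me3SiCl, −78 → 0 °C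
Reagents that add atoms: chlorotrimethylsilane, C[Si](C)(C)Cl
Why: γ-Deprotonation of the β-methoxy crotonate and O-silylation of the dienolate (silyl dienolate formation) should give the vinylogous silyl ketene acetal, used without purification.

Step 3
Reactants: 6 2-geranyl-3,4-dimethoxybenzaldehyde; 9 1,3-dimethoxy-1-(trimethylsilyloxy)buta-1,3-diene
Product: 11 (6S)-6-(2-geranyl-3,4-dimethoxyphenyl)-4-methoxy-5,6-dihydro-2H-pyran-2-one, via silyl aldol adduct 10 (not isolated)
Conditions: Ti(OiPr)4/(S)-BINOL (1:1, 20 mol %), 4 Å MS, CH2Cl2, 0 °C; then CF3CO2H (cat.), 0 °C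
Reagents that add atoms: none
Why: Catalytic asymmetric hetero-Diels–Alder reaction in its stepwise form (vinylogous Mukaiyama aldol addition, then acid-induced lactonisation with loss of methanol), in which the titanium BINOLate should expose the Si face of the bound aldehyde and so set the carbinol carbon, the future C2, as S.

Step 4
Reactants: 12 tert-butyl acetoacetate; 13 prenyl bromide
Product: 14 tert-butyl 2-acetyl-5-methylhex-4-enoate
Conditions: K2CO3, acetone, reflux
Reagents that add atoms: none
Why: Acetoacetic ester alkylation, the potassium enolate being C-alkylated by one equivalent of the reactive primary allylic bromide.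

Step 5
Reactants: 14 tert-butyl 2-acetyl-5-methylhex-4-enoate; 11 (6S)-6-(2-geranyl-3,4-dimethoxyphenyl)-4-methoxy-5,6-dihydro-2H-pyran-2-one
Product: 18 tert-butyl 4-[(2S)-2-(2-geranyl-3,4-dimethoxyphenyl)-4-oxo-2,3-dihydro-4H-pyran-6-yl]-3-oxo-2-prenylbutanoate, via sodium enolate 15 (not isolated), via dianion 16 (not isolated), via lactol adduct 17 (not isolated)
Conditions: 14 (2.2 equiv), NaH, THF, 0 °C; n-BuLi, 0 °C; 11, −78 → −30 °C; then 1 M HCl, THF, 0 °C
Reagents that add atoms: water, O
Why: Carbanion 1,2-addition followed by a Stork–Danheiser-type transposition: the terminal carbon of the acetoacetate dianion should add once to the lactone carbonyl, and dilute acid then ionises the vinylogous lactol, water enters at C4 and methanol leaves, which turns the δ-lactone into the 6-substituted 2,3-dihydro-4H-pyran-4-one without touching C2.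

Step 6
Reactants: 18 tert-butyl 4-[(2S)-2-(2-geranyl-3,4-dimethoxyphenyl)-4-oxo-2,3-dihydro-4H-pyran-6-yl]-3-oxo-2-prenylbutanoate
Product: 21 (2S)-5,7-dihydroxy-2-(2-geranyl-3,4-dimethoxyphenyl)-6-prenylchroman-4-one, via acylketene 19 (not isolated), via 4aH-dienone 20 (not isolated)
Conditions: xylenes (0.01 M), 125 °C, slow N2 stream
Reagents that add atoms: none
Why: Proposed new method: heating the tert-butyl β-keto ester should expel tert-butanol to give the α-oxo ketene 19 (the route by which tert-butyl acetoacetates transfer their acyl group), and enolisation of its chain ketone toward the doubly activated methylene lines up ketene, enol and the pyranone C5=C6 bond as a hydroxy-dienylketene. A thermal 6π-electrocyclisation, the ring-closing event of the Danheiser benzannulation and the closest known reaction type, then joins the ketene carbon to pyranone C5 (the C4a–C5 bond) and gives dienone 20, which tautomerises to the resorcinol ring A. Ring A thus closes as a six-membered carbocycle in a disrotatory 6π process that amounts to a Claisen-type C-acylation of the vinylogous ester (formally 6-enolendo-exo-dig). No stereocentre is created, since C4a becomes aromatic, and C2 from step 3 never meets base, so ring C cannot open by retro-oxa-Michael reaction. The step needs C-acylation at C5 in preference to O-acylation and ketene dimerisation: the oxygen that would otherwise trap the ketene as a 2-pyranone is the ring oxygen O1, already alkylated by C2, the C4 carbonyl oxygen could only close an eight-membered ring, and high dilution holds back dimers.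

Step 7
Reactants: 21 (2S)-5,7-dihydroxy-2-(2-geranyl-3,4-dimethoxyphenyl)-6-prenylchroman-4-one
Product: 22 (2S)-5-hydroxy-7-methoxy-2-(2-geranyl-3,4-dimethoxyphenyl)-6-prenylchroman-4-one (CNP0112088.1)
Conditions: Me3SiCHN2 (1.1 equiv), PhMe/MeOH, 0 °C
Reagents that add atoms: (trimethylsilyl)diazomethane, C[Si](C)(C)C=[N+]=[N-]
Why: O-Methylation with a diazomethane equivalent should occur only at the more acidic, non-chelated 7-hydroxyl, because the 5-hydroxyl is held in a hydrogen bond to the C4 carbonyl.

**Compound list**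
1 | veratraldehyde (3,4-dimethoxybenzaldehyde) | COc1ccc(C=O)cc1OC | starting material
2 | geranyl bromide ((2E)-1-bromo-3,7-dimethylocta-2,6-diene) | CC(C)=CCC/C(C)=C/CBr | starting material
3 | lithium α-amino alkoxide from 1 and lithium N,N,N'-trimethylethylenediamide | [Li+].[O-]C(N(C)CCN(C)C)c1ccc(OC)c(OC)c1 | intermediate
4 | C2-lithiated amino alkoxide | [Li+].[O-]C(N(C)CCN(C)C)c1ccc(OC)c(OC)c1[Li] | intermediate
5 | C2-geranylated amino alkoxide | [Li+].[O-]C(N(C)CCN(C)C)c1ccc(OC)c(OC)c1C/C=C(\C)CCC=C(C)C | intermediate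
6 | 2-geranyl-3,4-dimethoxybenzaldehyde | O=Cc1ccc(OC)c(OC)c1C/C=C(\C)CCC=C(C)C | intermediate
7 | methyl (2E)-3-methoxybut-2-enoate | COC(=O)/C=C(\C)OC | starting material
8 | lithium dienolate of 7 | [Li+].C=C(OC)C=C(OC)[O-] | intermediate
9 | 1,3-dimethoxy-1-(trimethylsilyloxy)buta-1,3-diene (ketene acetal geometry as formed) | C=C(OC)C=C(OC)O[Si](C)(C)C | intermediate
10 | methyl (5S)-5-(2-geranyl-3,4-dimethoxyphenyl)-3-methoxy-5-(trimethylsilyloxy)pent-2-enoate | COC(=O)C=C(OC)C[C@@H](c1ccc(OC)c(OC)c1C/C=C(\C)CCC=C(C)C)O[Si](C)(C)C | intermediate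
11 | (6S)-6-(2-geranyl-3,4-dimethoxyphenyl)-4-methoxy-5,6-dihydro-2H-pyran-2-one | O=C1C=C(OC)C[C@@H](c2ccc(OC)c(OC)c2C/C=C(\C)CCC=C(C)C)O1 | intermediate
12 | tert-butyl acetoacetate | CC(=O)CC(=O)OC(C)(C)C | starting material
13 | prenyl bromide (1-bromo-3-methylbut-2-ene) | CC(C)=CCBr | starting material
14 | tert-butyl 2-acetyl-5-methylhex-4-enoate | CC(=O)C(CC=C(C)C)C(=O)OC(C)(C)C | intermediate
15 | sodium enolate of 14 | [Na+].CC([O-])=C(CC=C(C)C)C(=O)OC(C)(C)C | intermediate
16 | sodium lithium dianion of 14 (terminal carbanion) | [Na+].[Li+].[CH2-]C([O-])=C(CC=C(C)C)C(=O)OC(C)(C)C | intermediate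
17 | tert-butyl 4-[(6S)-6-(2-geranyl-3,4-dimethoxyphenyl)-2-hydroxy-4-methoxy-5,6-dihydro-2H-pyran-2-yl]-3-oxo-2-prenylbutanoate | CC(C)(C)OC(=O)C(CC=C(C)C)C(=O)CC1(O)C=C(OC)C[C@@H](c2ccc(OC)c(OC)c2C/C=C(\C)CCC=C(C)C)O1 | intermediate
18 | tert-butyl 4-[(2S)-2-(2-geranyl-3,4-dimethoxyphenyl)-4-oxo-2,3-dihydro-4H-pyran-6-yl]-3-oxo-2-prenylbutanoate | CC(C)(C)OC(=O)C(CC=C(C)C)C(=O)CC1=CC(=O)C[C@@H](c2ccc(OC)c(OC)c2C/C=C(\C)CCC=C(C)C)O1 | intermediate
19 | acylketene: (2S)-2-(2-geranyl-3,4-dimethoxyphenyl)-6-[2-oxo-3-(oxomethylidene)-6-methylhept-5-enyl]-2,3-dihydro-4H-pyran-4-one | O=C=C(CC=C(C)C)C(=O)CC1=CC(=O)C[C@@H](c2ccc(OC)c(OC)c2C/C=C(\C)CCC=C(C)C)O1 | intermediate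
20 | (2S)-7-hydroxy-2-(2-geranyl-3,4-dimethoxyphenyl)-6-prenyl-2,3-dihydro-4aH-chromene-4,5-dione | O=C1C(CC=C(C)C)=C(O)C=C2O[C@H](c3ccc(OC)c(OC)c3C/C=C(\C)CCC=C(C)C)CC(=O)C12 | intermediate
21 | (2S)-5,7-dihydroxy-2-(2-geranyl-3,4-dimethoxyphenyl)-6-prenylchroman-4-one | Oc1cc2c(c(O)c1CC=C(C)C)C(=O)C[C@@H](c1ccc(OC)c(OC)c1C/C=C(\C)CCC=C(C)C)O2 | intermediate
22 | (2S)-5-hydroxy-7-methoxy-2-(2-geranyl-3,4-dimethoxyphenyl)-6-prenylchroman-4-one (CNP0112088.1) | COc1cc2c(c(O)c1CC=C(C)C)C(=O)C[C@@H](c1ccc(OC)c(OC)c1C/C=C(\C)CCC=C(C)C)O2 | target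

Total step count: 7
Longest linear sequence: 5 steps (1, 3, 5, 6, 7)

**Steps most likely to fail**

1. Step 6 (the labelled step). The acylketene may be diverted before the weakly nucleophilic pyranone C5 is acylated: recapture by tert-butanol, dimerisation, or loss of isobutene followed by decarboxylation of the keto acid. Fallback with known chemistry, from 18 back to 21: 18 is heated with methanol in toluene, where the acylketene is captured by the alcohol (the thermal ester exchange of tert-butyl β-keto esters), to give methyl 4-[(2S)-2-(2-geranyl-3,4-dimethoxyphenyl)-4-oxo-2,3-dihydro-4H-pyran-6-yl]-3-oxo-2-prenylbutanoate F1. F1 is then cyclised with Mg(OMe)2 in methanol at 0 to 25 °C, the base-mediated Claisen cyclisation established for open 3,5,7-triketo esters, the chelated extended enolate attacking the ester through pyranone C5. A short contact time and a cold acidic quench are used to limit reversible opening of ring C, and the product is 21.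

2. Step 5. The dianion may act as a base: proton transfer from C5 of the lactone and β-elimination of the carboxylate oxygen would open the ring and erase the stereocentre; attack at C4 with displacement of methoxide is a second possible diversion. Fallback, from 10 back to 18: the aldol adduct 10 is not cyclised but desilylated under buffered conditions (Bu4NF/AcOH) to methyl (5S)-5-(2-geranyl-3,4-dimethoxyphenyl)-5-hydroxy-3-methoxypent-2-enoate F2 and resilylated (tBuMe2SiCl, imidazole, DMF) to methyl (5S)-5-[(tert-butyldimethylsilyl)oxy]-5-(2-geranyl-3,4-dimethoxyphenyl)-3-methoxypent-2-enoate F3. This acyclic ester has only a silyloxide as β-leaving group, so Claisen acylation of dianion 16 by it should give tert-butyl (9S)-9-[(tert-butyldimethylsilyl)oxy]-9-(2-geranyl-3,4-dimethoxyphenyl)-7-methoxy-3,5-dioxo-2-prenylnon-6-enoate F4. Aqueous HF in MeCN then removes the silyl group, and the freed hydroxyl closes the dihydropyranone with loss of methanol to give 18.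

3. Step 3. Addition to the electron-rich, ortho-substituted aldehyde may be slow, so that an uncatalysed pathway lowers the enantioselectivity, and the Lewis acid may trigger intramolecular carbonyl-ene closure of the aldehyde onto the neighbouring geranyl alkene. Fallback, from 6 back to 11: the silyl dienolate 2,2-dimethyl-6-methylidene-4-(trimethylsilyloxy)-6H-1,3-dioxine F5 is made from 2,2,6-trimethyl-4H-1,3-dioxin-4-one with LiN(iPr)2 and Me3SiCl. It is added to 6 under Cu(OTf)2/Tol-BINAP/(Bu4N)(Ph3SiF2) catalysis (ligand antipode chosen for the S carbinol), a vinylogous aldol addition that runs through a chiral copper dienolate and does not rely on Lewis-acid activation of the aldehyde. Acidic work-up gives 6-[(2S)-2-(2-geranyl-3,4-dimethoxyphenyl)-2-hydroxyethyl]-2,2-dimethyl-4H-1,3-dioxin-4-one F6. Heating F6 in toluene (acylketene captured by the hydroxyl) gives (6S)-6-(2-geranyl-3,4-dimethoxyphenyl)oxane-2,4-dione F7, and O-methylation of its enol with Me2SO4 and K2CO3 in acetone gives 11.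

**Further compounds**
F1 | step 6 | methyl 4-[(2S)-2-(2-geranyl-3,4-dimethoxyphenyl)-4-oxo-2,3-dihydro-4H-pyran-6-yl]-3-oxo-2-prenylbutanoate | COC(=O)C(CC=C(C)C)C(=O)CC1=CC(=O)C[C@@H](c2ccc(OC)c(OC)c2C/C=C(\C)CCC=C(C)C)O1
F2 | step 5 | methyl (5S)-5-(2-geranyl-3,4-dimethoxyphenyl)-5-hydroxy-3-methoxypent-2-enoate | COC(=O)C=C(OC)C[C@@H](c1ccc(OC)c(OC)c1C/C=C(\C)CCC=C(C)C)O
F3 | step 5 | methyl (5S)-5-[(tert-butyldimethylsilyl)oxy]-5-(2-geranyl-3,4-dimethoxyphenyl)-3-methoxypent-2-enoate | COC(=O)C=C(OC)C[C@@H](c1ccc(OC)c(OC)c1C/C=C(\C)CCC=C(C)C)O[Si](C)(C)C(C)(C)C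
F4 | step 5 | tert-butyl (9S)-9-[(tert-butyldimethylsilyl)oxy]-9-(2-geranyl-3,4-dimethoxyphenyl)-7-methoxy-3,5-dioxo-2-prenylnon-6-enoate | CC(C)(C)OC(=O)C(CC=C(C)C)C(=O)CC(=O)C=C(OC)C[C@@H](c1ccc(OC)c(OC)c1C/C=C(\C)CCC=C(C)C)O[Si](C)(C)C(C)(C)C
F5 | step 3 | 2,2-dimethyl-6-methylidene-4-(trimethylsilyloxy)-6H-1,3-dioxine | C=C1C=C(O[Si](C)(C)C)OC(C)(C)O1
F6 | step 3 | 6-[(2S)-2-(2-geranyl-3,4-dimethoxyphenyl)-2-hydroxyethyl]-2,2-dimethyl-4H-1,3-dioxin-4-one | CC1(C)OC(=O)C=C(C[C@@H](c2ccc(OC)c(OC)c2C/C=C(\C)CCC=C(C)C)O)O1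
F7 | step 3 | (6S)-6-(2-geranyl-3,4-dimethoxyphenyl)oxane-2,4-dione | O=C1CC(=O)C[C@@H](c2ccc(OC)c(OC)c2C/C=C(\C)CCC=C(C)C)O1
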